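**Retrosynthetic overview**
1. Target ⇒ its tri-O-benzyl ether ⇒ 5,7-bis(benzyloxy)-6-(piperidinyl)chromone + 4-(benzyloxy)phenylboronic acid. A catalyst-controlled conjugate addition sets flavanone C2, and ring B arrives last.
2. Chromone (ring C) ⇒ o-hydroxyacetophenone ⇒ aryl silyl ether. The one ring-A oxygen para to the piperidine is kept different (silyl) from the two flanking benzyl ethers, so ring C can close only one way.
3. N-Methylpiperidine ⇒ 2-aryl cyclic ketimine (asymmetric transfer hydrogenation sets piperidine C2, then N-methylation) ⇒ cyclopentanone oxime tosylate + 1,3-bis(benzyloxy)-5-silyloxybenzene. A Beckmann ring expansion turns the five-membered carbocycle into the six-membered azacycle, and ring A captures the ring-expanded imidoyl cation in the same flask.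
4. Enabling feature: piperidine C2 is bonded to C6 of ring A, a carbon flanked by the oxygen-bearing C5 and C7 and para to C8a–O1. This phloroglucinol-type carbon is nucleophilic enough to take up an imidoyl cation. N1 and C2 of the piperidine map onto N and the C=N carbon of cyclopentanone oxime, and piperidine C6 is the migrated CH2.
5. Order of ring formation: ring A (bought), piperidine (step 3, by expansion), ring C (step 7), ring B attached (step 8).

Key step: step 3

Remark: 3,5-bis(benzyloxy)phenol is taken as a purchasable starting material; the sense of induction in the two catalytic asymmetric steps is assigned by analogy, and the mirror-image catalyst or ligand is available in each case.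

Step 1
Reactants: 1 cyclopentanone oxime
Product: 2 cyclopentanone O-(p-toluenesulfonyl)oxime
Conditions: TsCl, Et3N, CH2Cl2, −20 → 0 °C; used at once
Reagents that add atoms: p-toluenesulfonyl chloride, Cc1ccc(cc1)S(Cl)(=O)=O
Why: O-sulfonylation of the oxime under amine base at low temperature gives the sulfonate before any rearrangement sets in, and no stereocentre is involved.

Step 2
Reactants: 3 3,5-bis(benzyloxy)phenol
Product: 4 [3,5-bis(benzyloxy)phenoxy]triisopropylsilane
Conditions: i-Pr3SiCl, imidazole, DMF, 25 °C
Reagents that add atoms: chlorotriisopropylsilane, CC(C)[Si](Cl)(C(C)C)C(C)C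
Why: Silyl ether formation at the single free phenol marks the oxygen that later becomes the pyranone oxygen and adds the bulk that steers step 3.

Step 3
Reactants: 2 cyclopentanone O-(p-toluenesulfonyl)oxime; 4 [3,5-bis(benzyloxy)phenoxy]triisopropylsilane
Product: 6 6-[2,6-bis(benzyloxy)-4-(triisopropylsilyloxy)phenyl]-2,3,4,5-tetrahydropyridine, via imidoyl tosylate 5 (not isolated)
Conditions: Et2AlCl (2.2 equiv), CH2Cl2, −78 → 0 °C; aq. NaOH/Rochelle salt work-up
Reagents that add atoms: none
Why: Proposed new method: Et2AlCl ionises the N–O bond of 2 with a concerted anti 1,2-shift of a ring CH2 from carbon to nitrogen (Beckmann rearrangement), so the five-membered carbocycle becomes the six-membered azacycle as the strained cyclic nitrilium ion, held as its covalent imidoyl sulfonate 5; arene 4 then attacks the imidoyl carbon and rearomatises (Houben–Hoesch-type Friedel–Crafts step) to give ketimine 6 as its aluminium complex. The closest known reaction types are the organoaluminium-promoted Beckmann rearrangement of cycloalkanone oxime sulfonates with capture of the imidoyl cation by trialkylalanes or enol silyl ethers, and the Hoesch acylation of phloroglucinol ethers by nitrilium ions; intermolecular capture by a neutral arene is the untested part. No ring is closed by cyclisation: the six-membered ring arises by ring expansion through the carbon-to-nitrogen shift, and the aryl–C2 bond forms in the same operation. No stereocentre is created, since C2 is trigonal in 6 and is set in step 4. The step needs site selectivity on ring A for the carbon between the two benzyloxy groups, which the triisopropylsilyl group should secure by shielding both positions next to it. It also needs capture by the arene rather than ethyl transfer, which the poor alkyl-donor ability of Et2AlCl and the high nucleophilicity of the trioxygenated ring favour, and the aluminium-bound ketimine is deactivated, so mono-arylation is expected.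

Step 4
Reactants: 6 6-[2,6-bis(benzyloxy)-4-(triisopropylsilyloxy)phenyl]-2,3,4,5-tetrahydropyridine
Product: 8 (2S)-2-[2,6-bis(benzyloxy)-4-(triisopropylsilyloxy)phenyl]-1-methylpiperidine, via secondary amine 7 (not isolated)
Conditions: RuCl(p-cymene)[(S,S)-TsDPEN] (2 mol %), HCO2H/Et3N (5:2), MeCN, 25 °C; then 37% aq. CH2O, 60 °C
Reagents that add atoms: formaldehyde, C=O
Why: Noyori–Ikariya asymmetric transfer hydrogenation of the cyclic ketimine through its iminium formate sets piperidine C2 under catalyst control (the (S,S) catalyst is the one expected to give S, and its mirror image is used if a first run shows the opposite sense), and Eschweiler–Clarke methylation with the formate already present then installs N-methyl without touching the new centre.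

Step 5
Reactants: 8 (2S)-2-[2,6-bis(benzyloxy)-4-(triisopropylsilyloxy)phenyl]-1-methylpiperidine
Product: 9 1-{2,4-bis(benzyloxy)-3-[(2S)-1-methylpiperidin-2-yl]-6-(triisopropylsilyloxy)phenyl}ethan-1-one
Conditions: AcOH, (CF3CO)2O, 85% H3PO4 (cat.), CH2Cl2, 0 → 25 °C
Reagents that add atoms: acetic acid, CC(O)=O
Why: Friedel–Crafts acylation by the mixed acetic trifluoroacetic anhydride occurs at the only kind of free ring position (the two are equivalent through rotation about the aryl–piperidine bond), with the amine masked as its ammonium salt and no chelating Lewis acid present that could strip a benzyl ether.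

Step 6
Reactants: 9 1-{2,4-bis(benzyloxy)-3-[(2S)-1-methylpiperidin-2-yl]-6-(triisopropylsilyloxy)phenyl}ethan-1-one
Product: 10 1-{2,4-bis(benzyloxy)-6-hydroxy-3-[(2S)-1-methylpiperidin-2-yl]phenyl}ethan-1-one
Conditions: Bu4NF, THF, 0 °C; aq. NH4Cl
Reagents that add atoms: none
Why: Fluoride-mediated desilylation cleaves the aryl silyl ether selectively over the benzyl ethers and frees only the oxygen para to the piperidine, now ortho to the acetyl group.

Step 7
Reactants: 10 1-{2,4-bis(benzyloxy)-6-hydroxy-3-[(2S)-1-methylpiperidin-2-yl]phenyl}ethan-1-one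
Product: 12 5,7-bis(benzyloxy)-6-[(2S)-1-methylpiperidin-2-yl]-4H-chromen-4-one, via enaminone 11 (not isolated)
Conditions: Me2NCH(OMe)2, toluene, 100 °C; then conc. aq. HCl, CH2Cl2, 25–40 °C
Reagents that add atoms: N,N-dimethylformamide dimethyl acetal, COC(OC)N(C)C
Why: Condensation of the methyl ketone with the amide acetal gives the enaminone, and acid then triggers conjugate addition of the only free phenol and loss of dimethylamine (enaminone route to chromones, 6-endo closure), so the pyranone oxygen is unambiguously the one para to the piperidine.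

Step 8
Reactants: 12 5,7-bis(benzyloxy)-6-[(2S)-1-methylpiperidin-2-yl]-4H-chromen-4-one; 13 4-(benzyloxy)phenylboronic acid
Product: 14 (2S)-5,7-bis(benzyloxy)-2-[4-(benzyloxy)phenyl]-6-[(2S)-1-methylpiperidin-2-yl]chroman-4-one
Conditions: Pd(OCOCF3)2 (5 mol %), (R)-t-BuPyOX (6 mol %), NH4PF6 (30 mol %), H2O (5 equiv), CF3CO2H (1 equiv, amine salt), ClCH2CH2Cl, 60 °C
Reagents that add atoms: none
Why: Palladium-catalysed asymmetric conjugate addition of an arylboronic acid to a chromone with a pyridine–oxazoline ligand (Hayashi–Miyaura-type 1,4-addition) creates flavanone C2 under catalyst control; the (R) ligand is chosen because its antipode is known to give R adducts with cyclic enones of the same facial topology, and the remote piperidine centre, kept as its trifluoroacetate salt, should have no influence.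

Step 9
Reactants: 14 (2S)-5,7-bis(benzyloxy)-2-[4-(benzyloxy)phenyl]-6-[(2S)-1-methylpiperidin-2-yl]chroman-4-one
Product: 15 (2S)-5,7-dihydroxy-2-(4-hydroxyphenyl)-6-[(2S)-1-methylpiperidin-2-yl]chroman-4-one
Conditions: H2 (1 atm), Pd/C (10 wt %), EtOAc/MeOH, 25 °C
Reagents that add atoms: none
Why: Catalytic hydrogenolysis of the three aryl benzyl ethers under neutral conditions should leave both stereocentres untouched, since no base is present to open the flavanone ring, and the reaction is stopped at full debenzylation to spare the benzylic C–N and C–O bonds.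

**Compound list**
1 | cyclopentanone oxime | ON=C1CCCC1 | starting material
2 | cyclopentanone O-(p-toluenesulfonyl)oxime | Cc1ccc(cc1)S(=O)(=O)ON=C1CCCC1 | intermediate
3 | 3,5-bis(benzyloxy)phenol | Oc1cc(OCc2ccccc2)cc(OCc2ccccc2)c1 | starting material
4 | [3,5-bis(benzyloxy)phenoxy]triisopropylsilane | CC(C)[Si](Oc1cc(OCc2ccccc2)cc(OCc2ccccc2)c1)(C(C)C)C(C)C | intermediate
5 | 3,4,5,6-tetrahydropyridin-2-yl p-toluenesulfonate (imidoyl tosylate, covalent form of the six-membered cyclic nitrilium ion; not isolated) | Cc1ccc(cc1)S(=O)(=O)OC1=NCCCC1 | intermediate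
6 | 6-[2,6-bis(benzyloxy)-4-(triisopropylsilyloxy)phenyl]-2,3,4,5-tetrahydropyridine | N1=C(CCCC1)c1c(OCc2ccccc2)cc(O[Si](C(C)C)(C(C)C)C(C)C)cc1OCc1ccccc1 | intermediate
7 | (2S)-2-[2,6-bis(benzyloxy)-4-(triisopropylsilyloxy)phenyl]piperidine (not isolated) | N1CCCC[C@H]1c1c(OCc2ccccc2)cc(O[Si](C(C)C)(C(C)C)C(C)C)cc1OCc1ccccc1 | intermediate
8 | (2S)-2-[2,6-bis(benzyloxy)-4-(triisopropylsilyloxy)phenyl]-1-methylpiperidine | CN1CCCC[C@H]1c1c(OCc2ccccc2)cc(O[Si](C(C)C)(C(C)C)C(C)C)cc1OCc1ccccc1 | intermediate
9 | 1-{2,4-bis(benzyloxy)-3-[(2S)-1-methylpiperidin-2-yl]-6-(triisopropylsilyloxy)phenyl}ethan-1-one | CN1CCCC[C@H]1c1c(OCc2ccccc2)cc(O[Si](C(C)C)(C(C)C)C(C)C)c(C(C)=O)c1OCc1ccccc1 | intermediate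
10 | 1-{2,4-bis(benzyloxy)-6-hydroxy-3-[(2S)-1-methylpiperidin-2-yl]phenyl}ethan-1-one | CN1CCCC[C@H]1c1c(OCc2ccccc2)cc(O)c(C(C)=O)c1OCc1ccccc1 | intermediate
11 | (E)-1-{2,4-bis(benzyloxy)-6-hydroxy-3-[(2S)-1-methylpiperidin-2-yl]phenyl}-3-(dimethylamino)prop-2-en-1-one (not isolated) | CN1CCCC[C@H]1c1c(OCc2ccccc2)cc(O)c(C(=O)/C=C/N(C)C)c1OCc1ccccc1 | intermediate
12 | 5,7-bis(benzyloxy)-6-[(2S)-1-methylpiperidin-2-yl]-4H-chromen-4-one | CN1CCCC[C@H]1c1c(OCc3ccccc3)cc2c(c1OCc1ccccc1)C(=O)C=CO2 | intermediate
13 | 4-(benzyloxy)phenylboronic acid | OB(O)c1ccc(OCc2ccccc2)cc1 | starting material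
14 | (2S)-5,7-bis(benzyloxy)-2-[4-(benzyloxy)phenyl]-6-[(2S)-1-methylpiperidin-2-yl]chroman-4-one | CN1CCCC[C@H]1c1c(OCc3ccccc3)cc2c(c1OCc1ccccc1)C(=O)C[C@@H](c1ccc(OCc3ccccc3)cc1)O2 | intermediate
15 | (2S)-5,7-dihydroxy-2-(4-hydroxyphenyl)-6-[(2S)-1-methylpiperidin-2-yl]chroman-4-one | CN1CCCC[C@H]1c1c(O)cc2c(c1O)C(=O)C[C@@H](c1ccc(O)cc1)O2 | target

**Step count and risks**
Total steps: 9. Longest linear sequence: 8 steps (steps 2–9 from compound 3; equally steps 1 and 3–9 from compound 1).

Steps most likely to fail:

Step 3 (proposed new method). The ring-expanded imidoyl cation may be captured by an ethyl group or chloride from aluminium, or may oligomerise, before the arene attacks. The arene may also attack at a carbon next to the silyl ether. Fallback, separating ring expansion from C–C bond formation with known chemistry: compound 2 is warmed in aqueous dioxane to give piperidin-2-one F1 (classical Beckmann rearrangement, still the ring expansion). F1 is activated with (CF3SO2)2O and 2-fluoropyridine in CH2Cl2 at −78 → 0 °C to 3,4,5,6-tetrahydropyridin-2-yl trifluoromethanesulfonate F2, which is not isolated. Arene 4 is then added; Friedel–Crafts capture of triflic-anhydride-activated secondary amides by electron-rich arenes is known. The fallback sets out from 2 and returns to the route at 6.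

Step 4. Hydride transfer to a ketimine that carries a 2,6-disubstituted aryl group may be slow, and facial selectivity may be poor. Fallback by resolution: compound 6 is reduced with NaBH4 in MeOH to racemic 2-[2,6-bis(benzyloxy)-4-(triisopropylsilyloxy)phenyl]piperidine F3. Crystallisation with O,O′-di-p-toluoyltartaric acid, the required enantiomer being chosen by trial, should give the less soluble salt of the S amine, the (2S)-amine di-p-toluoyltartrate F4. Aqueous NaOH liberates the free amine. The fallback sets out from 6 and returns to the route at 7, which is then methylated as in the second half of step 4 to give 8.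

Step 8. Insertion into the electron-rich, crowded chromone may be sluggish, so that protodeboronation of the boronic acid outruns addition, or selectivity may erode. Fallback by chalcone cyclisation and diastereomer separation: compound 10 undergoes Claisen–Schmidt condensation with 4-(benzyloxy)benzaldehyde (KOH, EtOH) to give (E)-1-{2,4-bis(benzyloxy)-6-hydroxy-3-[(2S)-1-methylpiperidin-2-yl]phenyl}-3-[4-(benzyloxy)phenyl]prop-2-en-1-one F5. Oxa-Michael cyclisation (NaOAc, EtOH, reflux) should give 14 together with its C2 epimer, (2R)-5,7-bis(benzyloxy)-2-[4-(benzyloxy)phenyl]-6-[(2S)-1-methylpiperidin-2-yl]chroman-4-one F6. The two are diastereomers because the piperidine centre is fixed, so they can be separated by chromatography, and F6 is recycled by re-equilibration through F5 under the same conditions. The fallback sets out from 10 and returns to the route at 14.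

**Further compounds**
F1 | step 3 | piperidin-2-one | O=C1CCCCN1
F2 | step 3 | 3,4,5,6-tetrahydropyridin-2-yl trifluoromethanesulfonate | FC(F)(F)S(=O)(=O)OC1=NCCCC1
F3 | step 4 | racemic 2-[2,6-bis(benzyloxy)-4-(triisopropylsilyloxy)phenyl]piperidine | N1CCCCC1c1c(OCc2ccccc2)cc(O[Si](C(C)C)(C(C)C)C(C)C)cc1OCc1ccccc1
F4 | step 4 | (2S)-2-[2,6-bis(benzyloxy)-4-(triisopropylsilyloxy)phenyl]piperidine O,O′-di-p-toluoyltartrate salt (tartrate stereochemistry not shown) | N1CCCC[C@H]1c1c(OCc2ccccc2)cc(O[Si](C(C)C)(C(C)C)C(C)C)cc1OCc1ccccc1.C(C(C(=O)O)OC(=O)c1ccc(C)cc1)(C(=O)O)OC(=O)c1ccc(C)cc1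
F5 | step 8 | (E)-1-{2,4-bis(benzyloxy)-6-hydroxy-3-[(2S)-1-methylpiperidin-2-yl]phenyl}-3-[4-(benzyloxy)phenyl]prop-2-en-1-one | CN1CCCC[C@H]1c1c(OCc2ccccc2)cc(O)c(C(=O)/C=C/c2ccc(OCc3ccccc3)cc2)c1OCc1ccccc1
F6 | step 8 | (2R)-5,7-bis(benzyloxy)-2-[4-(benzyloxy)phenyl]-6-[(2S)-1-methylpiperidin-2-yl]chroman-4-one | CN1CCCC[C@H]1c1c(OCc3ccccc3)cc2c(c1OCc1ccccc1)C(=O)C[C@H](c1ccc(OCc3ccccc3)cc1)O2
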